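South-east is its neighbour south-west read twice as late, so one reckoning has to serve both.

    L → E (k1 = 8.07 × 10⁻⁵ s⁻¹)
    G ⇌ L, rate k2*(csat - [L]) (k2 = 0.00235 s⁻¹, csat = 95 mM)
    L + Q → J + D (k3 = 0.00491 L mol⁻¹ s⁻¹)
    Z + L → Q + D (k4 = 0.00561 L mol⁻¹ s⁻¹)
    Q + D → Q.D (k5 = 6.09 × 10⁻⁵ L mol⁻¹ s⁻¹)

- south-west: Z 1.3 M; G 95 mM (held); time 1.5 h
- south-east: Z 1.3 M; G 95 mM (held); time 3.0 h

- which of the two there is more of at the end, south-west (J / Q)
- which of the two there is more of at the end, south-east (J / Q)
- Q at the end, in percent of the Z charged, south-west
- Q at the end, in percent of the Z charged, south-east

- I start with the transfer of G and the step Z + L → Q + D. L lasts 1.6 min against the Z charged, far shorter than the run, so it stays near 0.0232 M, where transfer meets use. I hold it there, which makes Z pseudo-first-order. The fraction of Z left, x, is then 49.6% at south-west and 24.6% at south-east. This flat L is my weakest step for south-east. With this step alone, Q would be 50.4% and 75.4% of the Z charged.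
- Now I add L + Q → J + D. Its rate constant over that of Z + L is the selectivity factor s = 0.875. Both steps take the same L, so L cancels when one rate is divided by the other. Q as a fraction q of the Z charged then follows from x: q = (x^s − x)/(1 − s). That gives 36.3% at south-west and 37.7% at south-east. In this reduced flask q peaks where s·q = x, at x = 34.4%, so south-west stands before the peak and south-east after it.
- Last come the other two steps. L → E runs at 8.07 × 10⁻⁵ s⁻¹ against 0.00729 s⁻¹ for L with Z, so I drop it. Q + D → Q.D stays, and D ends near 0.838 M and 1.47 M. Drawing Q and D as straight lines from zero to their end values, I put what this step takes from Q at 3.34% and 12.2% of the charge. The straight line is a poor picture for south-east, where my q has already passed its peak and so stood above the line earlier in the run, which makes the second figure a low estimate.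
- I commit to Q at 33.0% against J at 14.1% for south-west, and Q at 25.5% against J at 37.7% for south-east.
- The forecast says Q leads at south-west with Q at 32.8%, and J leads at south-east with Q at 24.3%, on the ground that “Dissolution is slower than consumption, so L sits at a quasi-steady level”.
- The simulation gives Q 33.7% and J 14.4% at south-west, and Q 25.2% and J 41.9% at south-east.
- The rate of Z + L over that of L + Q is x/(s·q). At south-west the end readings make it 1.63, and at south-east 0.795, where the computed ratio of L use is 0.79. So the two readings lie on either side of 1. At south-west, raising Z alone to 2.16 M or cutting the time alone to 0.925 h moves Q by 6 points.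
- The neighbour is south-east charged with 0.52 M of Z. Its x of 3.6% and s give q = 14.8%. The computed Q there is 12.2%, beside Q.D 8.75%.

(The constants come from no measurement; the flask was simulated.)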